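The earlier runs and the new flask come from a simulation on assumed constants; noise was put on by code.

The spring run, with 20 µM of enzyme, reads 20.3% in the target column at 15.0 min. That column already counts the crystals, so it is the sum you are asked for, and adding the crystals column to it counts them twice.

| flask | starting material | enzyme | remark | time |
|---|---|---|---|---|
| dawn | 0.10 M | 5 µM | run made earlier |  |
| spring | 0.10 M | 20 µM | run made earlier |  |
| midnight | 0.20 M | 10 µM | run made earlier |  |
| flask | 0.10 M | 10 µM |  | 20 min |

| run | time / min | target / % | crystals / % |
|---|---|---|---|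
| dawn | 1.33 | 0.9 | 0.1 |
| dawn | 2.00 | 1.6 | 0 |
| dawn | 4.00 | 1.2 | 0 |
| dawn | 6.00 | 1.0 | 0.3 |
| dawn | 10.0 | 3.6 | 0.8 |
| dawn | 15.0 | 5.8 | 3.1 |
| spring | 1.00 | 1.2 | 0 |
| spring | 3.00 | 4.6 | 0.4 |
| spring | 6.00 | 8.1 | 3.6 |
| spring | 8.00 | 10.0 | 5.0 |
| spring | 12.0 | 15.6 | 11.1 |
| spring | 15.0 | 20.3 | 14.2 |
| midnight | 1.33 | 1.2 | 0.1 |
| midnight | 2.50 | 1.7 | 0 |
| midnight | 5.00 | 2.5 | 0 |
| midnight | 8.00 | 3.9 | 1.7 |
| midnight | 15.0 | 7.1 | 4.8 |

(readings scatter by 0.5 percentage points)

- for target the crystals are counted in
- as a solid, counted per litre of solution: crystals
- steps that have been proposed: starting material + enzyme <-> complex; complex <-> enzyme + target; crystals <-> target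

1. how much target and crystals together there is at 20 min, in percent of the starting material charged
2. concentration of target in solution at 20 min, in percent of saturation

Starting material binds the enzyme, the complex releases target, and the rate goes with [complex]. So divide what a run made by its enzyme and its time:

w = [target] / ([enzyme] · t) = 20.3% × 0.10 M / (20 µM × 15.0 min) = 67.7 min⁻¹

This w, the average turnover per enzyme at this charge, is the apparent turnover frequency. The midnight run, with twice the charge, reads 94.7 min⁻¹, a ratio of 1.40. The order in starting material therefore lies between zero and one. If w goes as [starting material] / (K + [starting material]), then: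

K = 2 [starting material] (ratio − 1) / (2 − ratio) = 0.133 M

K, the Michaelis constant, is the concentration that sets the order. As a reading, it lies above the charge of 0.10 M, which puts about 43.0% of the enzyme in the complex. The flask has the spring run's charge, so I carry w over, and the spring run went further in enzyme × time than the flask needs:

y = w [enzyme] t / [starting material] = 13.5%

I give no number of my own for saturation. The forecast says 21% and 400%: “The summed target + crystals tracks enzyme × time”. Its figure stands above mine, for I read the target column by itself.

    starting material + enzyme ⇌ complex (K = 9.10 M⁻¹, k = 1.30 × 10⁵ M⁻¹ min⁻¹)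
    complex ⇌ enzyme + target (K = 0.180 M, k = 150 min⁻¹)
    crystals ⇌ target, rate k3*(cs3 - [target]) while solid is left; crystals form when [target] > cs3 (solubility = 1.80 mM, k = 0.390 min⁻¹)

The flask gives 13.4%, with dissolved target at 192% of saturation, which is a w of 67.1 min⁻¹. Complex and enzyme relax with a half-life of 0.272 s at 20.0 min, far shorter than the 20 min of the run. At 9.76 min complex is made 1.00 times as fast as it is used up, a steady state, and it stands at 47.0% of the enzyme at 2.00 min and 43.8% at 20.0 min. For the same flask read at 5.0 min, w gives 3.38%, and that flask holds 3.48%.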